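A time constant of 17.6 min is what I read from the summer run, in which Q and E join to J over the catalyst L. I call it the clearing time: the time in which the fraction of the charged Q still unturned falls to 0.368 of what it was. I take it here over the first 9.5 min of the summer run. Q is the limiting reagent, with less Q than E in the summer charge, so its fraction is the one I follow.

| setting | summer | winter | midnight | autumn | dusk |
|---|---|---|---|---|---|
| Q | 0.500 M | 0.250 M | 0.500 M | 0.250 M | 0.500 M |
| E | 1.25 M | 1.00 M | 1.25 M | 1.25 M | 1.25 M |
| L | 0.0400 M | 0.0400 M | 0.0600 M | 0.0400 M | 0.0400 M |
| time |  |  |  |  | 38 min |

- summer run (time / min: [J] / M): 3.2: 0.082; 6.3: 0.144; 9.5: 0.209; 13: 0.265; 16: 0.316; 19: 0.355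
- winter run (time / min: [J] / M): 3.2: 0.050; 6.3: 0.102; 9.5: 0.131; 13: 0.161; 16: 0.186; 19: 0.205
- midnight run (time / min: [J] / M): 3.2: 0.117; 6.3: 0.203; 9.5: 0.280; 13: 0.352; 16: 0.401; 19: 0.441
- autumn run (time / min: [J] / M): 3.2: 0.055; 6.3: 0.100; 9.5: 0.138; 13: 0.170; 16: 0.202; 19: 0.217

(each reading ± 0.004 M)

- how the opening rate goes with [E] round the charge of the summer run: the exponent of the rate at two percent of Q gone to J
- how the opening rate goes with [L] round the charge of the summer run: the exponent of the rate at two percent of Q gone to J
- the winter run starts with 0.250 M less of Q and of E than the summer run, and with no J. Compared where both hold the same amount of Q, once fifteen percent of what the winter run was charged with has turned into J, is the winter run faster, slower or alike (within a tenth)?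
- J in the dusk run at 38 min, as a share of the Q charged

- Overall: Q + E -> J, with L as catalyst.
- Constant volume, constant temperature.
- Bound and free are read together.
- An order is taken over about fifteen percent of the charge, up and down.

I turn the settings one at a time. By hand I expect the clearing time to shorten in proportion to L. The midnight run, with L up by a factor of 1.50, reads 11.6 min, so the summer run is slower than the midnight run by a factor of 1.52. That makes my reading of the order in L 1.03.

For E, I expect a weak effect and compare two runs with the same Q. The winter run reads 12.8 min, and the autumn run, with more E, reads a shorter 11.8 min. My order in E is therefore 0.352, a small difference between two readings, and so a loose number.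

For Q, a plain exponential decay has one clearing time at any charge of Q. Yet the autumn run, with half the Q of the summer run, clears faster than the summer run, so I take the constant in these runs to drift shorter as Q falls. Between 13 min and 19 min, when the summer run holds about what the winter run holds, it reads 12.4 min. That is within a tenth of the winter value, a ratio of 1.03, so I call them alike.

I carry the drift over to the dusk run, which is the summer recipe taken to 38 min. The late stretch of the midnight run, stretched by the factor in L, gives a tail constant of 10.8 min. Starting from the fraction left at 19 min in the summer run, this leaves 5.02% unturned, so I expect 95.0% as J.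

The forecast gives 0.33 for E, 0.93 for L, alike and 95%, saying of the matched stretches that “they are alike, with no visible product inhibition or catalyst loss”.

The flask gives 0.21 for E, 0.99 for L, alike and 97.0%, so the forecast's order in E stands above the flask's by a factor of 1.53.

    L + Q + E → J + L (36.60 M⁻² min⁻¹)
    L + E ⇌ LE, settled at all times (3.140 M⁻¹)
    2 Q ⇌ Q2, settled at all times (45.20 M⁻¹)

The clearing time times ln(2) gives 12.2 min for the summer run, against the flask's 11.9 min for J to reach half the Q charged. Divided by the factor in L, the same constant gives 8.11 min for the midnight run, where the flask's time for that half is 7.99 min.

Readings and results were generated by integration for an exercise; noise was put on by code.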